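**Retrosynthetic overview**

- The target is reached last by O-geranylation of the C4' hydroxyl of the fully deprotected (R)-α-ketol. One hydrogenolysis before that removes the steering bromine at C6' and three benzyl groups.
- The strategy rests on ring A, where C1' carries the ketone carbon and the neighbouring C2' carries the hydroxyl hydrogen-bonded to it. This ortho pair is cut back to an aryne across C1'–C2' plus one carboxylate, which supplies both the C2' oxygen and the acyl carbon.
- The aryne partner is 5-(benzyloxy)-3-bromobenzyne, released from an ortho-silyl aryl triflate made from 4-(benzyloxy)phenol (dibromination, O-silylation, retro-Brook shift, triflation). The bromine, the future C6' substituent, decides which aryne carbon takes oxygen.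
- The acid partner is (R)-2-(benzyloxy)-3-[4-(benzyloxy)phenyl]propanoic acid from D-tyrosine (deamination with retention, benzylations, saponification). C2 is the only stereocentre and is never a reacting centre afterwards.
- Ring order: no ring is formed at any stage. Rings A and B are both bought as benzene rings and only substituted.

Key step: step 8

Remark: primed locants refer to ring A (C1' bears the acyl group), ring B is the 4-hydroxyphenyl ring and C2 is the carbinol carbon. Deamination of the α-amino acid by nitrous acid is taken to proceed with net retention, as is general for this reaction.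

**Route**

Step 1
Reactants: 1 4-(benzyloxy)phenol
Product: 2 4-(benzyloxy)-2,6-dibromophenol
Conditions: NBS (2.05 equiv), i-Pr2NH (0.1 equiv), CH2Cl2, 0 °C to rt, dark
Reagents that add atoms: N-bromosuccinimide, O=C1CCC(=O)N1Br
Why: Amine-catalysed electrophilic aromatic bromination should place bromine at both positions ortho to the free hydroxyl, the stronger director, since the para position is blocked by the benzyl ether and the ionic, dark conditions spare the benzylic CH2.

Step 2
Reactants: 2 4-(benzyloxy)-2,6-dibromophenol
Product: 3 [4-(benzyloxy)-2,6-dibromophenoxy]trimethylsilane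
Conditions: HMDS (1.0 equiv), THF, reflux; concentrate
Reagents that add atoms: hexamethyldisilazane, C[Si](C)(C)N[Si](C)(C)C
Why: O-silylation of the acidic phenol by a silazane is driven by loss of ammonia and should leave a salt-free silyl ether that can be lithiated directly.

Step 3
Reactants: 3 [4-(benzyloxy)-2,6-dibromophenoxy]trimethylsilane
Product: 6 4-(benzyloxy)-2-bromo-6-(trimethylsilyl)phenyl trifluoromethanesulfonate, via aryllithium 4 (not isolated), via lithium phenoxide 5 (not isolated)
Conditions: n-BuLi (1.05 equiv), THF, −78 °C; then Tf2O (1.2 equiv), −78 °C to rt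
Reagents that add atoms: trifluoromethanesulfonic anhydride, O=S(=O)(OS(=O)(=O)C(F)(F)F)C(F)(F)F
Why: Bromine–lithium exchange at one of the two equivalent C–Br bonds, much faster at −78 °C than deprotonation of the benzyl ether, is followed by a retro-Brook rearrangement (oxygen-to-carbon silyl shift) and O-triflation of the resulting phenoxide in the same flask.

Step 4
Reactants: 7 D-tyrosine
Product: 10 (R)-2-hydroxy-3-(4-hydroxyphenyl)propanoic acid, via diazonium carboxylate 8 (not isolated), via α-lactone 9 (not isolated)
Conditions: NaNO2 (1.5 equiv), 1 M H2SO4 aq, 0 °C to rt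
Reagents that add atoms: water, O
Why: Diazotisation of the α-amino acid gives a diazonium ion that the neighbouring carboxylate displaces with inversion, and water opens the α-lactone with a second inversion, so this deaminative hydroxylation should keep the (R) configuration of D-tyrosine.

Step 5
Reactants: 10 (R)-2-hydroxy-3-(4-hydroxyphenyl)propanoic acid; 11 benzyl bromide
Product: 12 benzyl (R)-3-[4-(benzyloxy)phenyl]-2-hydroxypropanoate
Conditions: BnBr (2.2 equiv), K2CO3 (2.5 equiv), DMF, rt
Reagents that add atoms: benzyl bromide (11), BrCc1ccccc1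
Why: Williamson-type O-alkylation should take place only at the carboxylate and the phenoxide, the two groups a carbonate base deprotonates, leaving the secondary alcohol free and the α-centre unenolised.

Step 6
Reactants: 12 benzyl (R)-3-[4-(benzyloxy)phenyl]-2-hydroxypropanoate; 11 benzyl bromide
Product: 13 benzyl (R)-2-(benzyloxy)-3-[4-(benzyloxy)phenyl]propanoate
Conditions: BnBr (1.5 equiv), Ag2O (1.5 equiv), CH2Cl2, rt, dark
Reagents that add atoms: benzyl bromide (11), BrCc1ccccc1
Why: Silver-oxide-mediated benzylation (halide abstraction by silver) etherifies the secondary alcohol under essentially neutral conditions, so the α-alkoxy ester centre should not epimerise as it might under alkoxide conditions.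

Step 7
Reactants: 13 benzyl (R)-2-(benzyloxy)-3-[4-(benzyloxy)phenyl]propanoate
Product: 14 (R)-2-(benzyloxy)-3-[4-(benzyloxy)phenyl]propanoic acid
Conditions: LiOH·H2O (1.5 equiv), THF/H2O 3:1, 0 °C to rt; then 1 M HCl
Reagents that add atoms: lithium hydroxide, [Li+].[OH-]
Why: Saponification of the unhindered benzyl ester by acyl–oxygen cleavage is fast at low temperature, and the carboxylate formed is no longer enolisable, so the C2 configuration should be kept.

Step 8
Reactants: 14 (R)-2-(benzyloxy)-3-[4-(benzyloxy)phenyl]propanoic acid; 6 4-(benzyloxy)-2-bromo-6-(trimethylsilyl)phenyl trifluoromethanesulfonate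
Product: 17 (R)-2-(benzyloxy)-1-[4-(benzyloxy)-2-bromo-6-hydroxyphenyl]-3-[4-(benzyloxy)phenyl]propan-1-one, via caesium carboxylate 15 (not isolated), via 5-(benzyloxy)-3-bromobenzyne 16 (not isolated)
Conditions: Cs2CO3 (0.5 equiv), MeOH, rt, evaporate and dry; then 6 (1.5 equiv), CsF (3 equiv), THF, 90 °C, sealed tube; 1 M HCl work-up
Reagents that add atoms: none
Why: Fluoride attacks silicon in 6 and expels triflate to give aryne 16; the carboxylate oxygen of 15 adds to the aryne carbon remote from bromine (the former C–Si carbon, future C2'), the aryl anion left on the carbon next to bromine (future C1') attacks the ester carbonyl to give a four-membered alkoxide, and C–O cleavage releases the ortho-acyl phenoxide, which is protonated on work-up. The closest known reaction type is the fluoride-induced insertion of arynes into the C–O bond of carboxylic acids to give ortho-hydroxyaryl ketones, an aryne-triggered anionic Fries-type acyl shift. No ring is closed, the four-membered alkoxide being only a transient, and the step forms the C2'–O and C1'–C(=O) bonds. No stereocentre is created; C2 comes from D-tyrosine, is not a reacting centre, and is shielded from enolisation because the acid reacts as its carboxylate and the product sits in the flask as a chelated caesium ortho-acylphenoxide (a vinylogous carboxylate). The step needs regioselective O-addition, which the bromine beside the triple bond should secure by inductive stabilisation of the adjacent carbanion and by distorting the aryne toward attack at the distal carbon, a bias much larger than the weak opposite one of the remote benzyloxy group; it also needs acyl capture of the aryl anion in preference to protonation, which the preformed dry caesium salt favours by removing the carboxylic proton. The geranyl chain is withheld until the end because its trisubstituted alkenes would undergo ene reactions with the aryne.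

Step 9
Reactants: 17 (R)-2-(benzyloxy)-1-[4-(benzyloxy)-2-bromo-6-hydroxyphenyl]-3-[4-(benzyloxy)phenyl]propan-1-one
Product: 18 (R)-1-(2,4-dihydroxyphenyl)-2-hydroxy-3-(4-hydroxyphenyl)propan-1-one
Conditions: H2 (1 atm), 10% Pd/C, NaOAc (1.5 equiv), EtOAc/MeOH 1:1, rt
Reagents that add atoms: none
Why: Heterogeneous palladium-catalysed hydrogenolysis should cleave the aryl C–Br bond and the three O-benzyl bonds in one operation, with NaOAc taking up HBr (a nitrogen base is avoided because it can retard benzyl ether cleavage), while the non-benzylic C2–O bond and the hydrogen-bonded aryl ketone should remain, so C2 is untouched.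

Step 10
Reactants: 18 (R)-1-(2,4-dihydroxyphenyl)-2-hydroxy-3-(4-hydroxyphenyl)propan-1-one; 19 geranyl bromide
Product: 20 (R)-1-{4-[(2E)-3,7-dimethylocta-2,6-dien-1-yloxy]-2-hydroxyphenyl}-2-hydroxy-3-(4-hydroxyphenyl)propan-1-one (CNP0159413.1)
Conditions: geranyl bromide (1.05 equiv), CsHCO3 (1.2 equiv), MeCN, 60 °C
Reagents that add atoms: geranyl bromide (19), CC(C)=CCC/C(C)=C/CBr
Why: In this Williamson ether synthesis the hydrogencarbonate should deprotonate essentially only the C4' hydroxyl, the most acidic one because it is para to the ketone, while the C2' hydroxyl is tied up in the hydrogen bond and the ring B phenol and the secondary alcohol stay protonated; direct displacement at the primary allylic carbon keeps the E alkene, and the mild base should not epimerise the α-ketol.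

**Compound list**

1 | 4-(benzyloxy)phenol | Oc1ccc(OCc2ccccc2)cc1 | starting material
2 | 4-(benzyloxy)-2,6-dibromophenol | Oc1c(Br)cc(OCc2ccccc2)cc1Br | intermediate
3 | [4-(benzyloxy)-2,6-dibromophenoxy]trimethylsilane | C[Si](C)(C)Oc1c(Br)cc(OCc2ccccc2)cc1Br | intermediate
4 | {5-(benzyloxy)-3-bromo-2-[(trimethylsilyl)oxy]phenyl}lithium | [Li]c1cc(OCc2ccccc2)cc(Br)c1O[Si](C)(C)C | intermediate
5 | lithium 4-(benzyloxy)-2-bromo-6-(trimethylsilyl)phenoxide | [Li+].[O-]c1c(Br)cc(OCc2ccccc2)cc1[Si](C)(C)C | intermediate
6 | 4-(benzyloxy)-2-bromo-6-(trimethylsilyl)phenyl trifluoromethanesulfonate | C[Si](C)(C)c1cc(OCc2ccccc2)cc(Br)c1OS(=O)(=O)C(F)(F)F | intermediate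
7 | D-tyrosine | N[C@H](Cc1ccc(O)cc1)C(=O)O | starting material
8 | (R)-2-diazonio-3-(4-hydroxyphenyl)propanoate | [O-]C(=O)[C@H]([N+]#N)Cc1ccc(O)cc1 | intermediate
9 | (S)-3-(4-hydroxybenzyl)oxiran-2-one | O=C1[C@H](Cc2ccc(O)cc2)O1 | intermediate
10 | (R)-2-hydroxy-3-(4-hydroxyphenyl)propanoic acid | OC(=O)[C@H](O)Cc1ccc(O)cc1 | intermediate
11 | benzyl bromide | BrCc1ccccc1 | starting material
12 | benzyl (R)-3-[4-(benzyloxy)phenyl]-2-hydroxypropanoate | O=C(OCc1ccccc1)[C@H](O)Cc1ccc(OCc2ccccc2)cc1 | intermediate
13 | benzyl (R)-2-(benzyloxy)-3-[4-(benzyloxy)phenyl]propanoate | O=C(OCc1ccccc1)[C@H](OCc1ccccc1)Cc1ccc(OCc2ccccc2)cc1 | intermediate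
14 | (R)-2-(benzyloxy)-3-[4-(benzyloxy)phenyl]propanoic acid | OC(=O)[C@H](OCc1ccccc1)Cc1ccc(OCc2ccccc2)cc1 | intermediate
15 | caesium (R)-2-(benzyloxy)-3-[4-(benzyloxy)phenyl]propanoate | [Cs+].[O-]C(=O)[C@H](OCc1ccccc1)Cc1ccc(OCc2ccccc2)cc1 | intermediate
16 | 5-(benzyloxy)-3-bromobenzyne (5-(benzyloxy)-3-bromo-1,2-didehydrobenzene) | BrC1=CC(OCc2ccccc2)=CC#C1 | intermediate
17 | (R)-2-(benzyloxy)-1-[4-(benzyloxy)-2-bromo-6-hydroxyphenyl]-3-[4-(benzyloxy)phenyl]propan-1-one | O=C(c1c(O)cc(OCc2ccccc2)cc1Br)[C@H](OCc1ccccc1)Cc1ccc(OCc2ccccc2)cc1 | intermediate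
18 | (R)-1-(2,4-dihydroxyphenyl)-2-hydroxy-3-(4-hydroxyphenyl)propan-1-one | O=C(c1ccc(O)cc1O)[C@H](O)Cc1ccc(O)cc1 | intermediate
19 | geranyl bromide, (2E)-1-bromo-3,7-dimethylocta-2,6-diene | CC(C)=CCC/C(C)=C/CBr | starting material
20 | (R)-1-{4-[(2E)-3,7-dimethylocta-2,6-dien-1-yloxy]-2-hydroxyphenyl}-2-hydroxy-3-(4-hydroxyphenyl)propan-1-one | CC(C)=CCC/C(C)=C/COc1ccc(C(=O)[C@H](O)Cc2ccc(O)cc2)c(O)c1 | target

**Step count**

Total: 10 steps. Longest linear sequence: 7 steps (steps 4, 5, 6, 7, 8, 9, 10, from D-tyrosine).

**Steps most likely to fail**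

1. Step 8. The caesium aryl anion formed beside bromine may expel bromide (giving a second aryne and oligomers) or be protonated to a simple aryl ester faster than it takes up the acyl group. Prolonged heating with fluoride may also erode the C2 configuration through enolisation of the transient aryl ester.
   Fallback (sets out from 14, returns at 18): the aryl–carbonyl bond would be made by a Weinreb ketone synthesis. Acid 14 is coupled with MeNHOMe·HCl (EDC·HCl, HOBt, i-Pr2NEt, CH2Cl2, 0 °C to rt) to give (R)-2-(benzyloxy)-3-[4-(benzyloxy)phenyl]-N-methoxy-N-methylpropanamide F1. Commercial 4-bromoresorcinol is dibenzylated with 11 and K2CO3 in DMF to give 2,4-bis(benzyloxy)-1-bromobenzene F2. Bromine–lithium exchange on F2 (n-BuLi, THF, −78 °C) gives [2,4-bis(benzyloxy)phenyl]lithium F3. F3 adds to F1 at −78 °C through the chelated tetrahedral intermediate to give, after aqueous work-up, (R)-2-(benzyloxy)-1-[2,4-bis(benzyloxy)phenyl]-3-[4-(benzyloxy)phenyl]propan-1-one F4. Hydrogenolysis of its four benzyl ethers (H2, Pd/C, EtOAc/MeOH, rt) gives 18.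

2. Step 10. Alkylation may spill over to the ring B phenoxide (double alkylation) once any stronger base equilibrium is reached, and the α-ketol may partly epimerise under base.
   Fallback (sets out from 18, returns at 20): a Mitsunobu etherification with geraniol (PPh3, DIAD, THF, 0 °C) replaces the bromide alkylation. Here the betaine is protonated by the most acidic hydroxyl, that at C4', and only this phenoxide is paired with the geranyloxyphosphonium ion. Site selection then rests on acidity under non-basic conditions, not on the nucleophilicity of a phenoxide mixture. No new compound is made on the way.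

3. Step 9. Hydrogenation may go on to reduce the aryl ketone to the benzylic alcohol or methylene, or debenzylation may stall through poisoning of the catalyst by bromide.
   Fallback (sets out from 17, returns at 18): the two reductive tasks are separated and hydrogen gas is avoided. Radical debromination of 17 (Bu3SnH, AIBN, toluene, 80 °C) gives (R)-2-(benzyloxy)-1-[4-(benzyloxy)-2-hydroxyphenyl]-3-[4-(benzyloxy)phenyl]propan-1-one F5. Its three benzyl ethers are then cleaved by BCl3 with pentamethylbenzene as cation scavenger (CH2Cl2, −78 °C), which leaves the ketone untouched and gives 18.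

**Further compounds**

F1 | step 8 | (R)-2-(benzyloxy)-3-[4-(benzyloxy)phenyl]-N-methoxy-N-methylpropanamide | CON(C)C(=O)[C@H](OCc1ccccc1)Cc1ccc(OCc2ccccc2)cc1
F2 | step 8 | 2,4-bis(benzyloxy)-1-bromobenzene | Brc1ccc(OCc2ccccc2)cc1OCc1ccccc1
F3 | step 8 | [2,4-bis(benzyloxy)phenyl]lithium | [Li]c1ccc(OCc2ccccc2)cc1OCc1ccccc1
F4 | step 8 | (R)-2-(benzyloxy)-1-[2,4-bis(benzyloxy)phenyl]-3-[4-(benzyloxy)phenyl]propan-1-one | O=C(c1ccc(OCc2ccccc2)cc1OCc1ccccc1)[C@H](OCc1ccccc1)Cc1ccc(OCc2ccccc2)cc1
F0 | step 10 | none | none
F5 | step 9 | (R)-2-(benzyloxy)-1-[4-(benzyloxy)-2-hydroxyphenyl]-3-[4-(benzyloxy)phenyl]propan-1-one | O=C(c1ccc(OCc2ccccc2)cc1O)[C@H](OCc1ccccc1)Cc1ccc(OCc2ccccc2)cc1
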